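**Retrosynthetic overview**

1. The target is a trans-2-aryl-3-(hydroxymethyl)-2,3-dihydro-1,4-benzodioxine (ring atoms O1, C2 with the guaiacyl ring, C3 with CH2OH, O4, C4a, C6 with the acrylic acid, C8a). The last step is desilylation with equilibration of C2; before it the acrylic acid is made by Knoevenagel–Doebner condensation and the CH2OH by glycol cleavage and reduction.
2. Key disconnection: C2–C3 and O4–C4a are formed in one operation. The C=O of (R)-glyceraldehyde acetonide is formally inserted between the benzylic C2–H bond and the aryl C4a–F bond of a benzyl 2-fluorophenyl ether (lithiation, carbonyl addition, intramolecular SNAr).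
3. Enabling feature: C2 is both benzylic to the guaiacyl ring and α to the aryl ether oxygen O1, so it can be lithiated. C4a is the benzo-ring carbon ortho to O1, so the C3 alkoxide reaches it through a six-membered transition state. The guaiacyl 4-OH para to C2 makes C2 epimerisable through a p-quinone methide, so only C3 has to be set in the key step.
4. Ring order: both benzene rings are bought (vanillin, 3-fluoro-4-hydroxybenzaldehyde) and joined by a Mitsunobu etherification; the 1,4-dioxane ring is the only ring formed (step 5).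

Key step: step 5

Remark on stereochemistry: compounds 10, 11, 13, 14 and 15 are carried as mixtures of C2 epimers (C2 is left unspecified in their SMILES). C3 keeps the spatial arrangement of the target from step 5 on, although its CIP letter changes with the substituent. C2 is set in step 9.

Remark on reagents: 7 is commercial and is best distilled just before use.

Assumption: (−)-8-phenylmenthyl glyoxylate, used only in one fallback, is taken to be attacked by the lithiated ether on the same face as by Grignard reagents, giving the (S)-α-hydroxy ester; if the sense were reversed, its enantiomer would be used.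

**Route**

Step 1
Reactants: 1 vanillin
Product: 2 3-methoxy-4-[tri(propan-2-yl)silyloxy]benzaldehyde
Conditions: TIPSCl, imidazole, DMF, rt
Reagents that add atoms: triisopropylsilyl chloride, CC(C)[Si](Cl)(C(C)C)C(C)C
Why: Imidazole-promoted O-silylation of the phenol; the bulky TIPS ether tolerates organolithium reagents and does not direct ortho-lithiation.

Step 2
Reactants: 2 3-methoxy-4-[tri(propan-2-yl)silyloxy]benzaldehyde
Product: 3 {3-methoxy-4-[tri(propan-2-yl)silyloxy]phenyl}methanol
Conditions: NaBH4, MeOH, 0 °C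
Reagents that add atoms: none
Why: Borohydride reduction of the aryl aldehyde to the benzylic alcohol should leave the aryl silyl ether untouched.

Step 3
Reactants: 3 {3-methoxy-4-[tri(propan-2-yl)silyloxy]phenyl}methanol; 4 3-fluoro-4-hydroxybenzaldehyde
Product: 5 3-fluoro-4-({3-methoxy-4-[tri(propan-2-yl)silyloxy]phenyl}methoxy)benzaldehyde
Conditions: PPh3, DIAD, THF, 0 °C → rt
Reagents that add atoms: none
Why: Mitsunobu etherification of the acidic fluorophenol with the primary benzylic alcohol should give the benzyl aryl ether without touching the aldehyde or the silyl ether.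

Step 4
Reactants: 5 3-fluoro-4-({3-methoxy-4-[tri(propan-2-yl)silyloxy]phenyl}methoxy)benzaldehyde
Product: 6 {4-[(4-(dimethoxymethyl)-2-fluorophenoxy)methyl]-2-methoxyphenoxy}tri(propan-2-yl)silane
Conditions: HC(OMe)3, PPTS (cat.), MeOH, rt
Reagents that add atoms: trimethyl orthoformate, COC(OC)OC; methanol, CO
Why: Acid-catalysed acetalisation masks the aldehyde against the organolithium of step 5; PPTS at room temperature should spare the silyl ether and the benzylic aryl ether.

Step 5
Reactants: 6 {4-[(4-(dimethoxymethyl)-2-fluorophenoxy)methyl]-2-methoxyphenoxy}tri(propan-2-yl)silane; 7 (R)-2,2-dimethyl-1,3-dioxolane-4-carbaldehyde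
Product: 10 (3S)-6-(dimethoxymethyl)-3-[(4R)-2,2-dimethyl-1,3-dioxolan-4-yl]-2-{3-methoxy-4-[tri(propan-2-yl)silyloxy]phenyl}-2,3-dihydro-1,4-benzodioxine (C2 epimers), via α-lithiated benzyl ether 8 (not isolated), via lithium alkoxide adduct 9 (not isolated)
Conditions: t-BuLi (1.1 equiv), THF, −78 °C; 7 (1.05 equiv), −78 °C; then KOt-Bu (0.3 equiv), DMPU, −78 → 65 °C; aq NH4Cl
Reagents that add atoms: none
Why: Proposed new method: t-BuLi, guided by the ether oxygen O1, should remove the benzylic α-oxy proton of 6 (future C2) to give 8, which adds to the aldehyde carbon of 7 (new C2–C3 bond) to give alkoxide 9; in the potassium/DMPU medium the C3 alkoxide then displaces the fluoride at C4a by intramolecular SNAr through a Meisenheimer intermediate (new O4–C4a bond), so that an aldehyde C=O is formally inserted between a benzylic C–H and an aryl C–F bond. The closest known reaction types are the α-lithiation and electrophile trapping of aryl benzyl ethers with t-BuLi at −78 °C, tandem carbonyl-addition/SNAr annulations of ortho-fluoroaryl substrates and alkoxide SNAr on unactivated aryl fluorides; their union in one flask on this substrate class is the new element. The only ring closed is the 1,4-dioxane ring, by 6-exo attack of O4 on C4a. C3 is set by Felkin–Anh addition to the α-alkoxy aldehyde (attack anti to the dioxolane C–O bond, giving the anti adduct that corresponds to 3R of the target), whereas C2 comes from a configurationally labile benzylic lithium, is not controlled here and is corrected in step 9. The step needs lithiation at the benzylic α-oxy C–H and not at the aryl C–H next to fluorine, which pre-coordination of t-BuLi to O1 and the benzylic activation should secure, and it needs O-arylation at C4a only, which the single C–F bond ortho to O1 and the six-membered transition state secure. The [1,2]-Wittig shift of 8 should be suppressed by holding −78 °C until the aldehyde is added, and the fluoride released is bound as insoluble LiF, which should spare the silyl ether.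

Step 6
Reactants: 10 (3S)-6-(dimethoxymethyl)-3-[(4R)-2,2-dimethyl-1,3-dioxolan-4-yl]-2-{3-methoxy-4-[tri(propan-2-yl)silyloxy]phenyl}-2,3-dihydro-1,4-benzodioxine (C2 epimers)
Product: 11 (3R)-3-[(1R)-1,2-dihydroxyethyl]-2-{3-methoxy-4-[tri(propan-2-yl)silyloxy]phenyl}-2,3-dihydro-1,4-benzodioxine-6-carbaldehyde (C2 epimers)
Conditions: AcOH–H2O–THF, 45 °C
Reagents that add atoms: water, O
Why: Mild aqueous acid hydrolysis should cleave both acetals (dimethyl acetal to the aldehyde, acetonide to the 1,2-diol) while the aryl TIPS ether and the benzylic aryl ether of the dioxane ring stay intact.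

Step 7
Reactants: 11 (3R)-3-[(1R)-1,2-dihydroxyethyl]-2-{3-methoxy-4-[tri(propan-2-yl)silyloxy]phenyl}-2,3-dihydro-1,4-benzodioxine-6-carbaldehyde (C2 epimers); 12 malonic acid
Product: 13 (2E)-3-[(3R)-3-[(1R)-1,2-dihydroxyethyl]-2-{3-methoxy-4-[tri(propan-2-yl)silyloxy]phenyl}-2,3-dihydro-1,4-benzodioxin-6-yl]prop-2-enoic acid (C2 epimers)
Conditions: pyridine, piperidine (cat.), 85 °C; aq HCl
Reagents that add atoms: none
Why: Knoevenagel–Doebner condensation with decarboxylation should give the (E)-cinnamic acid directly as the free acid, with the diol and the silyl ether unaffected.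

Step 8
Reactants: 13 (2E)-3-[(3R)-3-[(1R)-1,2-dihydroxyethyl]-2-{3-methoxy-4-[tri(propan-2-yl)silyloxy]phenyl}-2,3-dihydro-1,4-benzodioxin-6-yl]prop-2-enoic acid (C2 epimers)
Product: 15 (2E)-3-[(3R)-3-(hydroxymethyl)-2-{3-methoxy-4-[tri(propan-2-yl)silyloxy]phenyl}-2,3-dihydro-1,4-benzodioxin-6-yl]prop-2-enoic acid (C2 epimers), via C3 aldehyde 14 (not isolated)
Conditions: NaIO4, NaHCO3, THF–H2O, 0 °C; then NaBH4, 0 °C; aq HCl to pH 3
Reagents that add atoms: none
Why: Periodate glycol cleavage removes the extra carbon and immediate borohydride reduction of the labile α-aryloxy aldehyde gives the hydroxymethyl group; cold, near-neutral conditions should preserve C3 and the silyl ether shields the guaiacol from periodate.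

Step 9
Reactants: 15 (2E)-3-[(3R)-3-(hydroxymethyl)-2-{3-methoxy-4-[tri(propan-2-yl)silyloxy]phenyl}-2,3-dihydro-1,4-benzodioxin-6-yl]prop-2-enoic acid (C2 epimers)
Product: 18 (2E)-3-[(2R,3R)-2-(4-hydroxy-3-methoxyphenyl)-3-(hydroxymethyl)-2,3-dihydro-1,4-benzodioxin-6-yl]prop-2-enoic acid, via cis phenol epimer 16 (not isolated), via ring-opened quinone methide 17 (not isolated)
Conditions: TBAF (3 equiv), THF, 0 → 45 °C; aq HCl
Reagents that add atoms: none
Why: Fluoride desilylation frees the para-phenolate, which should reversibly expel the C8a aryloxide from C2 (retro-oxa-Michael to the p-quinone methide) and re-add it (oxa-Michael), so that the C2 epimers converge on the more stable trans-diequatorial (2R,3R) isomer while C3 is untouched.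

**Compound list**

1 | vanillin (4-hydroxy-3-methoxybenzaldehyde) | COc1cc(C=O)ccc1O | starting material
2 | 3-methoxy-4-[tri(propan-2-yl)silyloxy]benzaldehyde | COc1cc(C=O)ccc1O[Si](C(C)C)(C(C)C)C(C)C | intermediate
3 | {3-methoxy-4-[tri(propan-2-yl)silyloxy]phenyl}methanol | COc1cc(CO)ccc1O[Si](C(C)C)(C(C)C)C(C)C | intermediate
4 | 3-fluoro-4-hydroxybenzaldehyde | O=Cc1ccc(O)c(F)c1 | starting material
5 | 3-fluoro-4-({3-methoxy-4-[tri(propan-2-yl)silyloxy]phenyl}methoxy)benzaldehyde | COc1cc(COc2ccc(C=O)cc2F)ccc1O[Si](C(C)C)(C(C)C)C(C)C | intermediate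
6 | {4-[(4-(dimethoxymethyl)-2-fluorophenoxy)methyl]-2-methoxyphenoxy}tri(propan-2-yl)silane | COc1cc(COc2ccc(C(OC)OC)cc2F)ccc1O[Si](C(C)C)(C(C)C)C(C)C | intermediate
7 | (R)-2,2-dimethyl-1,3-dioxolane-4-carbaldehyde ((R)-glyceraldehyde acetonide) | CC1(C)OC[C@@H](O1)C=O | starting material
8 | α-lithiated 6 (lithium on the benzylic O–CH carbon, the future C2) | COc1cc(C([Li])Oc2ccc(C(OC)OC)cc2F)ccc1O[Si](C(C)C)(C(C)C)C(C)C | intermediate
9 | lithium (1S)-2-[4-(dimethoxymethyl)-2-fluorophenoxy]-1-[(4R)-2,2-dimethyl-1,3-dioxolan-4-yl]-2-{3-methoxy-4-[tri(propan-2-yl)silyloxy]phenyl}ethan-1-olate (anti adduct, epimers at the benzylic carbon) | COc1cc(C(Oc2ccc(C(OC)OC)cc2F)[C@H](O[Li])[C@H]3COC(C)(C)O3)ccc1O[Si](C(C)C)(C(C)C)C(C)C | intermediate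
10 | (3S)-6-(dimethoxymethyl)-3-[(4R)-2,2-dimethyl-1,3-dioxolan-4-yl]-2-{3-methoxy-4-[tri(propan-2-yl)silyloxy]phenyl}-2,3-dihydro-1,4-benzodioxine (C2 epimers) | COc1cc(C2Oc3ccc(C(OC)OC)cc3O[C@@H]2[C@H]4COC(C)(C)O4)ccc1O[Si](C(C)C)(C(C)C)C(C)C | intermediate
11 | (3R)-3-[(1R)-1,2-dihydroxyethyl]-2-{3-methoxy-4-[tri(propan-2-yl)silyloxy]phenyl}-2,3-dihydro-1,4-benzodioxine-6-carbaldehyde (C2 epimers) | COc1cc(C2Oc3ccc(C=O)cc3O[C@@H]2[C@H](O)CO)ccc1O[Si](C(C)C)(C(C)C)C(C)C | intermediate
12 | malonic acid | OC(=O)CC(=O)O | starting material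
13 | (2E)-3-[(3R)-3-[(1R)-1,2-dihydroxyethyl]-2-{3-methoxy-4-[tri(propan-2-yl)silyloxy]phenyl}-2,3-dihydro-1,4-benzodioxin-6-yl]prop-2-enoic acid (C2 epimers) | COc1cc(C2Oc3ccc(/C=C/C(=O)O)cc3O[C@@H]2[C@H](O)CO)ccc1O[Si](C(C)C)(C(C)C)C(C)C | intermediate
14 | (2E)-3-[(3S)-3-formyl-2-{3-methoxy-4-[tri(propan-2-yl)silyloxy]phenyl}-2,3-dihydro-1,4-benzodioxin-6-yl]prop-2-enoic acid (C2 epimers) | COc1cc(C2Oc3ccc(/C=C/C(=O)O)cc3O[C@@H]2C=O)ccc1O[Si](C(C)C)(C(C)C)C(C)C | intermediate
15 | (2E)-3-[(3R)-3-(hydroxymethyl)-2-{3-methoxy-4-[tri(propan-2-yl)silyloxy]phenyl}-2,3-dihydro-1,4-benzodioxin-6-yl]prop-2-enoic acid (C2 epimers) | COc1cc(C2Oc3ccc(/C=C/C(=O)O)cc3O[C@@H]2CO)ccc1O[Si](C(C)C)(C(C)C)C(C)C | intermediate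
16 | (2E)-3-[(2S,3R)-2-(4-hydroxy-3-methoxyphenyl)-3-(hydroxymethyl)-2,3-dihydro-1,4-benzodioxin-6-yl]prop-2-enoic acid (cis epimer of the target) | COc1cc([C@@H]2Oc3ccc(/C=C/C(=O)O)cc3O[C@@H]2CO)ccc1O | intermediate
17 | ring-opened p-quinone methide: (2E)-3-(4-hydroxy-3-{[(2S)-1-hydroxy-3-(3-methoxy-4-oxocyclohexa-2,5-dien-1-ylidene)propan-2-yl]oxy}phenyl)prop-2-enoic acid (oxygen-bearing carbon in the spatial arrangement of C3 of the target) | COC1=CC(=C[C@@H](CO)Oc2cc(/C=C/C(=O)O)ccc2O)C=CC1=O | intermediate
18 | (2E)-3-[(2R,3R)-2-(4-hydroxy-3-methoxyphenyl)-3-(hydroxymethyl)-2,3-dihydro-1,4-benzodioxin-6-yl]prop-2-enoic acid | COc1cc([C@H]2Oc3ccc(/C=C/C(=O)O)cc3O[C@@H]2CO)ccc1O | target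

**Step count**

Total step count: 9. Longest linear sequence: 9 steps (1 → 18); 4, 7 and 12 are bought.

**Steps most likely to fail**

Step 5 (proposed new method). Four processes may defeat it:
- lithiation at the aryl C–H flanked by fluorine and the acetal instead of the benzylic position;
- [1,2]-Wittig shift of the lithiated ether;
- low facial selectivity in the addition to 7;
- a sluggish SNAr, which would let the C3 alkoxide displace the C2 aryloxide (epoxide formation) instead of closing the ring.

The fallback uses known chemistry only, sets out from 7 and returns at 15. Commercial 4-bromo-2-methoxyphenol would be silylated to (4-bromo-2-methoxyphenoxy)tri(propan-2-yl)silane F1 and converted into the aryl Grignard reagent F2. Its addition to 7 would give the carbinol F3. Here the dioxolane carbon of 7 itself becomes C3, so this centre comes from the chiral pool with no facial-selectivity question; the carbinol carbon (future C2) forms as a mixture, which step 9 tolerates. The sodium alkoxide of F3 would displace the activated para-fluoride of commercial 3-bromo-4-fluorobenzaldehyde (intermolecular SNAr) to give the aryl ether F4. Aqueous acetic acid would remove the acetonide to give the diol F5. Pd-catalysed intramolecular C–O coupling of the secondary hydroxyl with the aryl bromide would give the benzodioxane aldehyde F6; six-membered closure should outpace seven-membered closure through the primary hydroxyl. Knoevenagel–Doebner condensation with 12 would deliver 15, and step 9 follows.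

Step 9. The equilibration may stop short of the trans isomer, or the quinone methide may drain into other pathways (loss of formaldehyde from the free hydroxymethyl group to give an enol ether, conjugate additions to the acrylate). The fallback sets out from 10 and returns at 11. Compound 10 would be desilylated with TBAF to the phenol F7. Its C2 epimers would be equilibrated with Cs2CO3 in DMF at a stage where the primary alcohol is still locked in the acetonide and no acrylic acid is present. The trans phenol F8 would be separated, the cis isomer being recycled through the same equilibration, and re-silylated (TIPSCl, imidazole) to F9, the single 2R isomer of 10. Steps 6 to 8 would then run on single isomers, rejoining the route at 11. The last step would become a plain buffered desilylation (TBAF/AcOH) of the (2R,3R) isomer of 15.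

Step 8. C3 may epimerise through the enol of the transient α-aryloxy aldehyde, or the C2 aryloxide may be lost by β-elimination, before the reduction takes place. The fallback sets out from 6 and returns at 15; it avoids the extra carbon, and hence the aldehyde, by bringing C3 in at the ester oxidation level. Compound 6 would be lithiated as in step 5 and added at −78 °C to (−)-8-phenylmenthyl glyoxylate F10 (from commercial (−)-8-phenylmenthol and glyoxylic acid). The auxiliary shields one face of the aldehyde, so protonation should give the (2S)-hydroxy ester F11. LiBH4 would reduce the ester to the diol F12 and return the auxiliary. KOt-Bu in THF–DMPU would close the dioxane ring by intramolecular SNAr through the secondary alkoxide to give the hydroxymethyl benzodioxane F13. Aqueous acetic acid would unmask the aldehyde F6, the compound already met in the first fallback, and Knoevenagel–Doebner condensation with 12 would rejoin the route at 15.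

**Further compounds**

F1 | step 5 | (4-bromo-2-methoxyphenoxy)tri(propan-2-yl)silane | COc1cc(Br)ccc1O[Si](C(C)C)(C(C)C)C(C)C
F2 | step 5 | {3-methoxy-4-[tri(propan-2-yl)silyloxy]phenyl}magnesium bromide | COc1cc([Mg]Br)ccc1O[Si](C(C)C)(C(C)C)C(C)C
F3 | step 5 | [(4R)-2,2-dimethyl-1,3-dioxolan-4-yl]{3-methoxy-4-[tri(propan-2-yl)silyloxy]phenyl}methanol (carbinol epimers) | COc1cc(C(O)[C@H]2COC(C)(C)O2)ccc1O[Si](C(C)C)(C(C)C)C(C)C
F4 | step 5 | 3-bromo-4-([(4R)-2,2-dimethyl-1,3-dioxolan-4-yl]{3-methoxy-4-[tri(propan-2-yl)silyloxy]phenyl}methoxy)benzaldehyde (epimers at the benzylic carbon) | COc1cc(C(Oc2ccc(C=O)cc2Br)[C@H]3COC(C)(C)O3)ccc1O[Si](C(C)C)(C(C)C)C(C)C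
F5 | step 5 | 3-bromo-4-[(2R)-2,3-dihydroxy-1-{3-methoxy-4-[tri(propan-2-yl)silyloxy]phenyl}propoxy]benzaldehyde (epimers at C1 of the propoxy chain) | COc1cc(C(Oc2ccc(C=O)cc2Br)[C@H](O)CO)ccc1O[Si](C(C)C)(C(C)C)C(C)C
F6 | step 5 | (3R)-3-(hydroxymethyl)-2-{3-methoxy-4-[tri(propan-2-yl)silyloxy]phenyl}-2,3-dihydro-1,4-benzodioxine-6-carbaldehyde (C2 epimers) | COc1cc(C2Oc3ccc(C=O)cc3O[C@@H]2CO)ccc1O[Si](C(C)C)(C(C)C)C(C)C
F7 | step 9 | 4-[(3S)-6-(dimethoxymethyl)-3-[(4R)-2,2-dimethyl-1,3-dioxolan-4-yl]-2,3-dihydro-1,4-benzodioxin-2-yl]-2-methoxyphenol (C2 epimers) | COc1cc(C2Oc3ccc(C(OC)OC)cc3O[C@@H]2[C@H]4COC(C)(C)O4)ccc1O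
F8 | step 9 | 4-[(2R,3S)-6-(dimethoxymethyl)-3-[(4R)-2,2-dimethyl-1,3-dioxolan-4-yl]-2,3-dihydro-1,4-benzodioxin-2-yl]-2-methoxyphenol (trans) | COc1cc([C@H]2Oc3ccc(C(OC)OC)cc3O[C@@H]2[C@H]4COC(C)(C)O4)ccc1O
F9 | step 9 | (2R,3S)-6-(dimethoxymethyl)-3-[(4R)-2,2-dimethyl-1,3-dioxolan-4-yl]-2-{3-methoxy-4-[tri(propan-2-yl)silyloxy]phenyl}-2,3-dihydro-1,4-benzodioxine (trans isomer of 10) | COc1cc([C@H]2Oc3ccc(C(OC)OC)cc3O[C@@H]2[C@H]4COC(C)(C)O4)ccc1O[Si](C(C)C)(C(C)C)C(C)C
F10 | step 8 | (1R,2S,5R)-5-methyl-2-(2-phenylpropan-2-yl)cyclohexyl 2-oxoacetate ((−)-8-phenylmenthyl glyoxylate) | O=CC(=O)O[C@@H]1C[C@H](C)CC[C@H]1C(C)(C)c2ccccc2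
F11 | step 8 | (1R,2S,5R)-5-methyl-2-(2-phenylpropan-2-yl)cyclohexyl (2S)-3-[4-(dimethoxymethyl)-2-fluorophenoxy]-2-hydroxy-3-{3-methoxy-4-[tri(propan-2-yl)silyloxy]phenyl}propanoate (C3 epimers) | COc1cc(C(Oc2ccc(C(OC)OC)cc2F)[C@H](O)C(=O)O[C@@H]3C[C@H](C)CC[C@H]3C(C)(C)c4ccccc4)ccc1O[Si](C(C)C)(C(C)C)C(C)C
F12 | step 8 | (2R)-3-[4-(dimethoxymethyl)-2-fluorophenoxy]-3-{3-methoxy-4-[tri(propan-2-yl)silyloxy]phenyl}propane-1,2-diol (C3 epimers) | COc1cc(C(Oc2ccc(C(OC)OC)cc2F)[C@H](O)CO)ccc1O[Si](C(C)C)(C(C)C)C(C)C
F13 | step 8 | [(3R)-6-(dimethoxymethyl)-2-{3-methoxy-4-[tri(propan-2-yl)silyloxy]phenyl}-2,3-dihydro-1,4-benzodioxin-3-yl]methanol (C2 epimers) | COc1cc(C2Oc3ccc(C(OC)OC)cc3O[C@@H]2CO)ccc1O[Si](C(C)C)(C(C)C)C(C)C
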